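The C7–OMe bond of the threo ether is the disconnection. The guaiacyl ring (ring A) carries the molecule's only free phenol, O4, and the benzylic carbon C7 sits para to it, so a two-electron oxidation turns ring A into a p-quinone methide whose exocyclic terminus is C7. In one operation a quinone-mediated anodic dehydrogenation forms this quinone methide and a chiral phosphoric acid steers 1,6-addition of methanol, creating the C7–O bond and the C7 stereocentre while ring A rearomatises. The precursor is the C7-deoxy ether, an (S)-1-guaiacyl-2-aryloxypropane, assembled from (R)-propylene oxide by copper-catalysed aryl Grignard opening and Mitsunobu inversion at C8.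

Key step: step 5

Remark: neolignan numbering is used (ring A = guaiacyl ring C1–C6 with O4; side chain C7–C8–C9; ring B = 4-allyl-2,6-dimethoxyphenyl, bonded to C8 through oxygen). The target as drawn is the threo (7S,8S) isomer. Which antipode of the phosphoric acid delivers it in step 5 is not predictable, so both are assumed to be tested.

Step 1
Reactants: 1 4-bromo-2-methoxyphenol
Product: 2 (4-bromo-2-methoxyphenoxy)(tert-butyl)dimethylsilane
Conditions: TBSCl, imidazole, DMF, rt
Reagents that add atoms: tert-butyldimethylsilyl chloride (TBSCl), CC(C)(C)[Si](C)(C)Cl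
Why: Imidazole-promoted silylation of a phenol (silyl ether formation) masks the acidic OH for the organomagnesium and Mitsunobu steps, and the aryl silyl ether can later be removed by fluoride without touching the allyl group.

Step 2
Reactants: 2 (4-bromo-2-methoxyphenoxy)(tert-butyl)dimethylsilane; 3 (R)-propylene oxide [(2R)-2-methyloxirane]
Product: 5 (2R)-1-[4-(tert-butyldimethylsilyloxy)-3-methoxyphenyl]propan-2-ol, via arylmagnesium bromide 4 (not isolated)
Conditions: Mg, THF, 40 °C; then CuI (10 mol %), 3, −30 → 0 °C
Reagents that add atoms: none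
Why: Copper-catalysed epoxide opening by an aryl Grignard reagent is an SN2 attack at the unsubstituted CH2, so no bond to the stereocentre is broken and the R configuration of 3 becomes the R carbinol at C8; the aryl silyl ether is inert to the organometallic.

Step 3
Reactants: 5 (2R)-1-[4-(tert-butyldimethylsilyloxy)-3-methoxyphenyl]propan-2-ol; 6 4-allyl-2,6-dimethoxyphenol
Product: 7 tert-butyl{4-[(2S)-2-(4-allyl-2,6-dimethoxyphenoxy)propyl]-2-methoxyphenoxy}dimethylsilane
Conditions: PPh3, DIAD, THF, 0 °C → rt
Reagents that add atoms: none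
Why: Mitsunobu etherification, in which the phosphonium-activated secondary alcohol is displaced by the phenoxide of 6 in an SN2 step that inverts C8 from R to S; the silyl ether and the allyl group are spectators.

Step 4
Reactants: 7 tert-butyl{4-[(2S)-2-(4-allyl-2,6-dimethoxyphenoxy)propyl]-2-methoxyphenoxy}dimethylsilane
Product: 8 4-[(2S)-2-(4-allyl-2,6-dimethoxyphenoxy)propyl]-2-methoxyphenol
Conditions: TBAF, AcOH, THF, 0 °C
Reagents that add atoms: none
Why: Fluoride cleaves the aryl O–Si bond (silyl ether deprotection) while acetic acid buffers the phenoxide, leaving the alkyl aryl ether, the C8 stereocentre and the allyl group untouched.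

Step 5
Reactants: 8 4-[(2S)-2-(4-allyl-2,6-dimethoxyphenoxy)propyl]-2-methoxyphenol
Product: 10 4-[(1S,2S)-2-(4-allyl-2,6-dimethoxyphenoxy)-1-methoxypropyl]-2-methoxyphenol, via p-quinone methide 9 (not isolated)
Conditions: DDQ (10 mol %), TRIP [3,3'-bis(2,4,6-triisopropylphenyl)-BINOL hydrogen phosphate, 10 mol %, the enantiomer that delivers 7S], MeOH (20 equiv), 3 Å MS, n-Bu4NPF6, CH2Cl2, RVC(+)/Pt(−), undivided cell, anode at the DDQH2 wave, 2.0 F/mol, −20 °C
Reagents that add atoms: methanol, CO
Why: Proposed new method: DDQ removes a hydride equivalent from C7 of the free 4-alkylguaiacol to give p-quinone methide 9 and DDQH2, the anode reoxidises DDQH2 while the cathode evolves H2, so the quinone stays catalytic and the charge passed caps the oxidation level. The phosphoric acid then binds the C4 carbonyl of 9 through P–OH and methanol through P=O, and 1,6-addition at C7 rearomatises ring A; no ring is closed. The closest known reaction types are the benzylic methoxylation of 4-alkylphenols by DDQ in methanol and phosphoric-acid-catalysed asymmetric 1,6-additions to p-quinone methides, whereas their merger under anodic turnover and face control on a β-aryloxy quinone methide are untested. The C7 stereocentre is set by the catalyst: with C8–H eclipsing C1=C7 (A1,3 strain) the (8S) centre holds its aryloxy group over the Si face and its methyl over the Re face of C7 (priorities C8 > C1 > H), threo (7S) needs methanol on the Si face, and because simple attack anti to the aryloxy group would lead to the erythro epimer the catalyst antipode that enforces Si attack must be found by running both. Chemoselectivity comes from the substrate, since only ring A has a free OH and phenols are dehydrogenated by DDQ much faster than the allylic CH2 of the fully etherified ring B, and from holding the anode at the mediator wave, below direct oxidation of either arene. Low temperature, a weak acid and a limited amount of methanol should keep the product ether from re-ionising and C8 from epimerising through the enol ether.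

Compound list
1 | 4-bromo-2-methoxyphenol | COc1cc(Br)ccc1O | starting material
2 | (4-bromo-2-methoxyphenoxy)(tert-butyl)dimethylsilane | COc1cc(Br)ccc1O[Si](C)(C)C(C)(C)C | intermediate
3 | (R)-propylene oxide [(2R)-2-methyloxirane] | C[C@@H]1CO1 | starting material
4 | [4-(tert-butyldimethylsilyloxy)-3-methoxyphenyl]magnesium bromide | COc1cc([Mg]Br)ccc1O[Si](C)(C)C(C)(C)C | intermediate (not isolated)
5 | (2R)-1-[4-(tert-butyldimethylsilyloxy)-3-methoxyphenyl]propan-2-ol | C[C@@H](O)Cc1ccc(O[Si](C)(C)C(C)(C)C)c(OC)c1 | intermediate
6 | 4-allyl-2,6-dimethoxyphenol | C=CCc1cc(OC)c(O)c(OC)c1 | starting material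
7 | tert-butyl{4-[(2S)-2-(4-allyl-2,6-dimethoxyphenoxy)propyl]-2-methoxyphenoxy}dimethylsilane | C=CCc1cc(OC)c(O[C@@H](C)Cc2ccc(O[Si](C)(C)C(C)(C)C)c(OC)c2)c(OC)c1 | intermediate
8 | 4-[(2S)-2-(4-allyl-2,6-dimethoxyphenoxy)propyl]-2-methoxyphenol | C=CCc1cc(OC)c(O[C@@H](C)Cc2ccc(O)c(OC)c2)c(OC)c1 | intermediate
9 | 4-[(2S)-2-(4-allyl-2,6-dimethoxyphenoxy)propylidene]-2-methoxycyclohexa-2,5-dien-1-one (p-quinone methide, alkene geometry not defined) | C=CCc1cc(OC)c(O[C@@H](C)C=C2C=CC(=O)C(OC)=C2)c(OC)c1 | intermediate (not isolated)
10 | 4-[(1S,2S)-2-(4-allyl-2,6-dimethoxyphenoxy)-1-methoxypropyl]-2-methoxyphenol | C=CCc1cc(OC)c(O[C@@H](C)[C@@H](OC)c2ccc(O)c(OC)c2)c(OC)c1 | target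

Total step count: 5
Longest linear sequence: 5 steps (1 → 2 → 5 → 7 → 8 → 10)

Steps most likely to fail

1. Step 5 (Proposed new method).
- What may go wrong: facial discrimination at C7 may be poor or favour the erythro epimer. The product ether or the allyl side chain of ring B may be over-oxidised once the phenol is consumed. The phenol may be oxidised directly at the electrode to dearomatised quinol ketals. C8 may erode through tautomerisation of the quinone methide to the enol ether.
- Mitigation within the step: a minor C7 epimer could be separated and re-equilibrated through the quinone methide with acid in methanol.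
- Fallback (known chemistry, C7 set by reagent control): it sets out from 6 and uses Grignard reagent 4. Mitsunobu coupling of 6 with methyl (R)-lactate (PPh3, DIAD, THF) should give, with inversion, methyl (2S)-2-(4-allyl-2,6-dimethoxyphenoxy)propanoate F1. MeNH(OMe)·HCl with i-PrMgCl (THF, −20 °C) should convert it into the Weinreb amide (2S)-2-(4-allyl-2,6-dimethoxyphenoxy)-N-methoxy-N-methylpropanamide F2. Addition of 4 (THF, −40 → 0 °C) should give the aryl ketone (2S)-2-(4-allyl-2,6-dimethoxyphenoxy)-1-[4-(tert-butyldimethylsilyloxy)-3-methoxyphenyl]propan-1-one F3. A non-chelating hydride (L-Selectride, THF, −78 °C) should reduce it under Felkin–Anh control to the threo alcohol (1S,2S)-2-(4-allyl-2,6-dimethoxyphenoxy)-1-[4-(tert-butyldimethylsilyloxy)-3-methoxyphenyl]propan-1-ol F4. Williamson methylation (NaH, MeI, THF, 0 °C), which breaks no bond at C7, should give tert-butyl{4-[(1S,2S)-2-(4-allyl-2,6-dimethoxyphenoxy)-1-methoxypropyl]-2-methoxyphenoxy}dimethylsilane F5. TBAF/AcOH then frees the phenol and the sequence comes back to the route at 10.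

2. Step 3.
- What may go wrong: the activated homobenzylic alcohol may eliminate to the conjugated propenylarene, or displacement by the di-ortho-substituted phenol may be sluggish, so that hydrazide alkylation takes over.
- Fallback (C8–O bond made on an α-hydroxy ester, which cannot form a styrene; C7–C8 bond made afterwards): it sets out from 6. Mitsunobu coupling with isobutyl (R)-lactate (PPh3, DIAD, THF) should give, with inversion, isobutyl (2S)-2-(4-allyl-2,6-dimethoxyphenoxy)propanoate F6. LiAlH4 (THF, 0 °C) should reduce it to (2S)-2-(4-allyl-2,6-dimethoxyphenoxy)propan-1-ol F7. TsCl/pyridine should give (2S)-2-(4-allyl-2,6-dimethoxyphenoxy)propyl 4-methylbenzenesulfonate F8. Copper-catalysed coupling of this primary tosylate with Grignard reagent 4 (Li2CuCl4 cat., THF, −20 °C → rt) leaves C8 untouched and comes back to the route at 7.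

3. Step 2.
- What may go wrong: bromide from the magnesium salts may open the epoxide to a bromohydrin, some attack may occur at the internal carbon, or the electron-rich Grignard reagent may form incompletely.
- Fallback (stereocentre from asymmetric ketone reduction in place of the chiral pool): it sets out from 2. Palladium-catalysed acetonylation through the tin enolate (isopropenyl acetate, Bu3SnOMe, PdCl2[P(o-tol)3]2 cat., toluene, 100 °C) should give 1-[4-(tert-butyldimethylsilyloxy)-3-methoxyphenyl]propan-2-one F9. An (R)-selective (anti-Prelog) alcohol dehydrogenase such as that of Lactobacillus brevis (NADP+, i-PrOH, pH 7 buffer, 30 °C) should reduce it to the R alcohol, coming back to the route at 5.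

Further compounds
F1 | step 5 | methyl (2S)-2-(4-allyl-2,6-dimethoxyphenoxy)propanoate | C=CCc1cc(OC)c(O[C@@H](C)C(=O)OC)c(OC)c1
F2 | step 5 | (2S)-2-(4-allyl-2,6-dimethoxyphenoxy)-N-methoxy-N-methylpropanamide | C=CCc1cc(OC)c(O[C@@H](C)C(=O)N(C)OC)c(OC)c1
F3 | step 5 | (2S)-2-(4-allyl-2,6-dimethoxyphenoxy)-1-[4-(tert-butyldimethylsilyloxy)-3-methoxyphenyl]propan-1-one | C=CCc1cc(OC)c(O[C@@H](C)C(=O)c2ccc(O[Si](C)(C)C(C)(C)C)c(OC)c2)c(OC)c1
F4 | step 5 | (1S,2S)-2-(4-allyl-2,6-dimethoxyphenoxy)-1-[4-(tert-butyldimethylsilyloxy)-3-methoxyphenyl]propan-1-ol | C=CCc1cc(OC)c(O[C@@H](C)[C@@H](O)c2ccc(O[Si](C)(C)C(C)(C)C)c(OC)c2)c(OC)c1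
F5 | step 5 | tert-butyl{4-[(1S,2S)-2-(4-allyl-2,6-dimethoxyphenoxy)-1-methoxypropyl]-2-methoxyphenoxy}dimethylsilane | C=CCc1cc(OC)c(O[C@@H](C)[C@@H](OC)c2ccc(O[Si](C)(C)C(C)(C)C)c(OC)c2)c(OC)c1
F6 | step 3 | isobutyl (2S)-2-(4-allyl-2,6-dimethoxyphenoxy)propanoate | C=CCc1cc(OC)c(O[C@@H](C)C(=O)OCC(C)C)c(OC)c1
F7 | step 3 | (2S)-2-(4-allyl-2,6-dimethoxyphenoxy)propan-1-ol | C=CCc1cc(OC)c(O[C@@H](C)CO)c(OC)c1
F8 | step 3 | (2S)-2-(4-allyl-2,6-dimethoxyphenoxy)propyl 4-methylbenzenesulfonate | C=CCc1cc(OC)c(O[C@@H](C)COS(=O)(=O)c2ccc(C)cc2)c(OC)c1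
F9 | step 2 | 1-[4-(tert-butyldimethylsilyloxy)-3-methoxyphenyl]propan-2-one | CC(=O)Cc1ccc(O[Si](C)(C)C(C)(C)C)c(OC)c1
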